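## The problem

Compound 19 is an unsymmetrical biflavonoid. A (2S)-flavanone (phloroglucinol-derived ring A, pyranone ring C, aryl ring B) and a flavone (rings D, F and E in the same order) are joined by a biaryl bond between the carbons of rings B and E that lie ortho to the phenol oxygens. The centre of the molecule is therefore a 2,2'-biphenol with two different arms. C2 of ring C is the only stereocentre, nothing else in the molecule can relay chirality to it, and it has to be set by a chiral reagent or catalyst. It is also the weak point: the C2–O1 bond is benzylic and β to the C4 ketone, so base opens ring C by retro-oxa-Michael reaction to an achiral 2'-hydroxychalcone, and acid can ionise it through a benzylic cation that the para oxygen of ring B stabilises. The flavone half is made with KOH and a hot oxidant, which a flavanone would not survive, and its vinylogous ester does not tolerate hydride or organometallic reagents; the flavone must therefore come first and the flavanone last. Six phenols have to be carried through and then freed without exposing the finished flavanone to acid or base. The enabling feature is ring A: it is a 3,5-dioxygenated phenyl ether whose two carbons ortho to O1 (C4a and its mirror image) are equivalent and activated by all three oxygens, so the aryl ketone bond C4–C4a can be closed by an intramolecular acylation that has no regiochemical choice to make.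

## Retrosynthesis

**19 from 18.** No skeletal bond is cut. The five phenols of rings A, D and E are held as benzyl ethers and the ring B phenol as a benzyl carbonate. The carbonate is an acyl-type, electron-poor group during the acidic ring closure, yet it falls in the same neutral hydrogenolysis as the ethers. An acetate would serve equally in the acid step but would need a separate solvolysis on the free flavanone. The forward reaction must cleave six benzyl–oxygen bonds without reducing the flavone or opening ring C.

**18 from 16.** Ring C is opened at the aryl ketone bond C4–C4a, which leads through the mixed anhydride 17 to the (S)-β-aryloxy acid 16. Among the bonds of ring C, O1–C2 lies on the pathway by which flavanones racemise. C2–C3, O1–C8a and the pair C3–C4/O1–C2 are weighed under "Roads not taken". C4–C4a is the cut whose forward reaction has no selectivity to win: the stereocentre is already present, the two ortho carbons of ring A are equivalent, and the product appears directly at the ketone oxidation level. Compound 16 has one ring fewer and an open chain. The acylation must proceed without ionising the benzylic C2–O1 bond.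

**16 from 13 through 15.** The carboxyl carbon C4 is traced to the internal carbon of a terminal alkene; the terminal CH2 is lost on cleavage. A β-hydroxy ester in place of the homoallylic alcohol would be prone to dehydration in the etherification, and a β-aryloxy ester could not be saponified without E1cB loss of the ring A phenoxide. The allyl group is inert until the alkene is cleaved. The forward steps must cleave a monosubstituted alkene beside the flavone C2=C3 bond and several electron-rich arenes.

**13 from 11 and 12.** The benzylic C2–O1 bond is cut, giving the (R)-carbinol 11 and the commercial phenol 12; a Mitsunobu reaction joins them with inversion. An iridium-catalysed branched allylic etherification was considered for the same bond. It needs a cinnamyl-type ester that the aldehyde 10 cannot supply without hydride reduction, an aryloxide base that could exchange acyl groups with the ring B carbonate, and a hydroboration next to the flavone. The Mitsunobu route uses the aldehyde the earlier steps deliver and runs under neutral conditions. It must proceed by clean SN2 displacement.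

**11 from 10.** The C2–C3 bond is cut: enantioselective allylation of the aromatic aldehyde 10 sets the only stereocentre under catalyst control. The reaction must give high facial selectivity and leave the flavone ketone and the carbonate untouched.

**10 from 9, and 9 from 6 and 7.** After removal of the carbonate, the biaryl bond between rings B and E is cut. A Suzuki–Miyaura coupling joins the bromoflavone 6, by way of its boronate 8, to the bromophenol aldehyde 7. Desymmetrising a symmetrical 2,2'-biphenol dialdehyde would be statistical; here the two halves are different from the outset. The ring E oxygen can stay a benzyl ether because it is not conjugated with C2. Only the ring B oxygen needs the acyl group, so 7 is coupled as the free phenol and acylated afterwards.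

**6 from 4, 4 from 2 and 3, 2 from 1.** Ring F is opened at O1–C2 and the C2–C3 double bond is traced to an aldol condensation of ketone 2 with aldehyde 3. Ketone 2 comes from selective benzylation of 1. These are the only strongly basic and hot oxidative steps, and they come before any stereocentre exists.

## Roads not taken

**Alternative 1:** Rhodium carbene insertion, cutting C2–C3.
- Forward step: the diazo β-keto ester A1, carrying the biaryl-flavone as a benzyl ether on the ring A oxygen, would give a divalent rhodium carbene with Rh2(PTTL)4. Insertion into the benzylic ether C–H would close ring C and set C2 in the tert-butyl (2S)-flavanone-3-carboxylate A2.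
- Merits: ring and stereocentre arise in one catalytic event from an achiral ether made by simple O-benzylation. This is better than the chosen plan, which spends steps 6 to 10 on the same result.
- Weak points: the ether oxygen sits 1,5 to the carbene carbon, so ylide formation at oxygen followed by a [1,2]-benzyl shift (Stevens pathway) competes with the less favoured 1,6-insertion. Acceptor/acceptor carbenes give weaker enantiocontrol than the donor/acceptor carbenes of the five-membered precedent. A2 is a β-keto ester with an aryloxide leaving group β to its enolate, so it can open and reclose with loss of configuration. Removing the tert-butyl ester needs acid while ring B is an electron-rich methoxymethyl ether. Two protecting-group families must then be removed from the free flavanone.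
- Comparison: against the step economy of A1 to A2, the chosen plan offers a ring closure with no competing pathway of comparable weight, a stereocentre that is never enolisable, and a single neutral deprotection.

**Alternative 2:** Formal [4+2] cycloaddition, cutting C3–C4 and O1–C2.
- Forward step: a chiral BINOL phosphoric acid would dehydrate the salicyl alcohol A3 to the o-quinone methide A4, which would add the biaryl 4-vinylphenol A5 to give the (2S)-flavan A6.
- Merits: it is the most convergent of the four plans. Two bonds, ring C and the stereocentre form in one catalytic step, and the ring B phenol is used productively instead of being protected. The chosen plan is linear and cannot match this.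
- Weak points: A6 is a flavan, and C4 must still be oxidised to the ketone. That oxidation must discriminate C4 from C2, which is benzylic, α to oxygen and para to a free phenol, and from the methoxymethyl CH2 groups. A6 can also re-ionise at C2 under the acid catalyst, and A5 is prone to polymerise.
- Comparison: the chosen plan sets against the convergence the fact that C4 arrives as the ketone and no late C–H oxidation is needed.

**Alternative 3:** Palladium etherification, cutting O1–C8a.
- Forward step: the (S)-carbinol A7, bearing a ring A aryl bromide, would close with Pd(OAc)2, a bulky di-tert-butylbiarylphosphine and Cs2CO3 to the (2S)-flavan hexabenzyl ether A8, with retention at carbon.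
- Merits: the stereocentre would come from an enantioselective ketone reduction, the most dependable asymmetric step of all four plans. The ring closure is free of acid, and the uniform benzyl protection is as economical as in the chosen plan.
- Weak points: A8 is again a flavan. Its C4 oxidation has to compete with C2 and with twelve benzylic ether hydrogens. The palladium alkoxide of a secondary benzylic alcohol can undergo β-hydride elimination, and the electron-rich aryl bromide slows the coupling. With the C4 ketone already in place, Cs2CO3 would dehydrate the β-hydroxy ketone.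
- Comparison: the chosen plan has the less robust stereo-defining pair (steps 6 and 7) but ends at the correct oxidation level.

Key step: step 10

Assumption: 3, 7 and 12 are taken as catalogue chemicals, and the facial sense of the (R)-configured phosphoric acid in step 6 is taken from simple aromatic aldehydes; the antipodal catalyst would be used if 11 proved to be the (S)-alcohol.

## Route

Step 1
Reactants: 1 2',4',6'-trihydroxyacetophenone
Product: 2 1-[2,4-bis(benzyloxy)-6-hydroxyphenyl]ethan-1-one
Conditions: BnBr (2.1 equiv), K2CO3, DMF, rt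
Reagents that add atoms: benzyl bromide, BrCc1ccccc1
Why: Williamson etherification; the hydroxyl next to the acetyl group is hydrogen-bonded to the carbonyl oxygen and is the least nucleophilic, so two equivalents of benzyl bromide should leave it free.

Step 2
Reactants: 2 1-[2,4-bis(benzyloxy)-6-hydroxyphenyl]ethan-1-one; 3 4-(benzyloxy)-3-bromobenzaldehyde
Product: 4 (E)-1-[2,4-bis(benzyloxy)-6-hydroxyphenyl]-3-[4-(benzyloxy)-3-bromophenyl]prop-2-en-1-one
Conditions: KOH (50% aq.), EtOH/THF, rt
Reagents that add atoms: none
Why: Claisen–Schmidt condensation: the enolate of 2 adds to the non-enolisable aldehyde 3 and the aldol dehydrates by E1cB to the conjugated (E)-enone; benzyl ethers and the aryl bromide are inert to hydroxide at room temperature.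

Step 3
Reactants: 4 (E)-1-[2,4-bis(benzyloxy)-6-hydroxyphenyl]-3-[4-(benzyloxy)-3-bromophenyl]prop-2-en-1-one
Product: 6 5,7-bis(benzyloxy)-2-[4-(benzyloxy)-3-bromophenyl]-4H-chromen-4-one, via racemic flavanone 5 (not isolated)
Conditions: I2 (10 mol%), DMSO, 130 °C
Reagents that add atoms: none
Why: Iodine-catalysed oxidative cyclisation of a 2'-hydroxychalcone: oxa-Michael closure to 5, iodination α to the ketone and loss of HI give the flavone, and DMSO returns the iodide to I2. The conditions are standard for benzyl-protected flavone precursors and leave the aryl bromide untouched.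

Step 4
Reactants: 6 5,7-bis(benzyloxy)-2-[4-(benzyloxy)-3-bromophenyl]-4H-chromen-4-one; 7 3-bromo-4-hydroxybenzaldehyde
Product: 9 3-{2-(benzyloxy)-5-[5,7-bis(benzyloxy)-4-oxo-4H-chromen-2-yl]phenyl}-4-hydroxybenzaldehyde, via flavone boronate 8 (not isolated)
Conditions: B2pin2, Pd(dppf)Cl2 (5 mol%), KOAc, 1,4-dioxane, 90 °C; then 7, K3PO4, H2O, 90 °C
Reagents that add atoms: none
Why: Miyaura borylation followed in the same flask by Suzuki–Miyaura coupling: zerovalent palladium inserts into the C–Br bond of 6 and transmetallates with the diboron reagent, and boronate 8 then couples with 7. The aldehyde keeps 7 reactive towards oxidative addition even as its phenoxide, and the flavone and benzyl ethers tolerate the mild aqueous base.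

Step 5
Reactants: 9 3-{2-(benzyloxy)-5-[5,7-bis(benzyloxy)-4-oxo-4H-chromen-2-yl]phenyl}-4-hydroxybenzaldehyde
Product: 10 benzyl 2-{2-(benzyloxy)-5-[5,7-bis(benzyloxy)-4-oxo-4H-chromen-2-yl]phenyl}-4-formylphenyl carbonate
Conditions: CbzCl, Et3N, DMAP (cat.), CH2Cl2, 0 °C
Reagents that add atoms: benzyl chloroformate, O=C(Cl)OCc1ccccc1
Why: O-acylation of a phenol with a chloroformate under amine base. The carbonate blocks the phenol for the Mitsunobu step, makes the ring B oxygen a poor donor for the acidic ring closure, and is later removed by the same hydrogenolysis as the ethers.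

Step 6
Reactants: 10 benzyl 2-{2-(benzyloxy)-5-[5,7-bis(benzyloxy)-4-oxo-4H-chromen-2-yl]phenyl}-4-formylphenyl carbonate
Product: 11 benzyl 2-{2-(benzyloxy)-5-[5,7-bis(benzyloxy)-4-oxo-4H-chromen-2-yl]phenyl}-4-[(1R)-1-hydroxybut-3-en-1-yl]phenyl carbonate
Conditions: allylB(pin) (1.5 equiv), (R)-3,3'-bis(2,4,6-triisopropylphenyl)-1,1'-binaphthyl-2,2'-diyl hydrogen phosphate (5 mol%), toluene, −30 °C; aqueous work-up
Reagents that add atoms: allylboronic acid pinacol ester, C=CCB1OC(C)(C)C(C)(C)O1
Why: Chiral phosphoric acid-catalysed allylboration of an aromatic aldehyde through a chair transition state in which the catalyst hydrogen-bonds to a boronate oxygen and the formyl hydrogen. The (R)-catalyst should deliver the allyl group to the Re face and set the carbinol centre as R. The flavone ketone, carbonate and benzyl ethers are inert to the allylboronate at −30 °C.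

Step 7
Reactants: 11 benzyl 2-{2-(benzyloxy)-5-[5,7-bis(benzyloxy)-4-oxo-4H-chromen-2-yl]phenyl}-4-[(1R)-1-hydroxybut-3-en-1-yl]phenyl carbonate; 12 3,5-bis(benzyloxy)phenol
Product: 13 benzyl 2-{2-(benzyloxy)-5-[5,7-bis(benzyloxy)-4-oxo-4H-chromen-2-yl]phenyl}-4-{(1S)-1-[3,5-bis(benzyloxy)phenoxy]but-3-en-1-yl}phenyl carbonate
Conditions: PPh3, DIAD, THF, 0 °C to rt
Reagents that add atoms: none
Why: Mitsunobu etherification: the alkoxyphosphonium ion of 11 is displaced by the phenoxide of 12 in an SN2 process with inversion, which turns the (R)-carbinol into the (S)-aryl ether. The acyloxy group on ring B disfavours the SN1 leakage known for 4-alkoxybenzylic alcohols.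

Step 8
Reactants: 13 benzyl 2-{2-(benzyloxy)-5-[5,7-bis(benzyloxy)-4-oxo-4H-chromen-2-yl]phenyl}-4-{(1S)-1-[3,5-bis(benzyloxy)phenoxy]but-3-en-1-yl}phenyl carbonate
Product: 15 benzyl 2-{2-(benzyloxy)-5-[5,7-bis(benzyloxy)-4-oxo-4H-chromen-2-yl]phenyl}-4-{(1S)-1-[3,5-bis(benzyloxy)phenoxy]-3-oxopropyl}phenyl carbonate, via vicinal diol 14 (not isolated)
Conditions: OsO4 (2 mol%), NaIO4 (4 equiv), 2,6-lutidine, 1,4-dioxane/H2O 3:1, rt; crude 15 used at once
Reagents that add atoms: osmium tetroxide OsO4, O=[Os](=O)(=O)=O; sodium periodate NaIO4, [Na+].[O-]I(=O)(=O)=O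
Why: Lemieux–Johnson oxidation: catalytic OsO4 dihydroxylates the monosubstituted alkene much faster than the electron-poor trisubstituted C2=C3 bond of the flavone, and NaIO4 cleaves diol 14 and regenerates the osmium oxidant. C2 is not a reacting centre.

Step 9
Reactants: 15 benzyl 2-{2-(benzyloxy)-5-[5,7-bis(benzyloxy)-4-oxo-4H-chromen-2-yl]phenyl}-4-{(1S)-1-[3,5-bis(benzyloxy)phenoxy]-3-oxopropyl}phenyl carbonate
Product: 16 (3S)-3-[3,5-bis(benzyloxy)phenoxy]-3-(3-{2-(benzyloxy)-5-[5,7-bis(benzyloxy)-4-oxo-4H-chromen-2-yl]phenyl}-4-{[(benzyloxy)carbonyl]oxy}phenyl)propanoic acid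
Conditions: NaClO2, NaH2PO4, 2-methyl-2-butene (large excess), t-BuOH/THF/H2O, 0 °C to rt
Reagents that add atoms: sodium chlorite NaClO2, [Na+].[O-]Cl=O
Why: Pinnick oxidation at about pH 4. The excess alkene removes hypochlorous acid before it can chlorinate ring A, and the weakly acidic medium avoids base-induced loss of the β-aryloxide.

Step 10
Reactants: 16 (3S)-3-[3,5-bis(benzyloxy)phenoxy]-3-(3-{2-(benzyloxy)-5-[5,7-bis(benzyloxy)-4-oxo-4H-chromen-2-yl]phenyl}-4-{[(benzyloxy)carbonyl]oxy}phenyl)propanoic acid
Product: 18 benzyl 2-{2-(benzyloxy)-5-[5,7-bis(benzyloxy)-4-oxo-4H-chromen-2-yl]phenyl}-4-[(2S)-5,7-bis(benzyloxy)-4-oxochroman-2-yl]phenyl carbonate, via mixed trifluoroacetic anhydride 17 (not isolated)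
Conditions: (CF3CO)2O (3 equiv), CH2Cl2, 0 °C; cold aq. NaHCO3 quench
Reagents that add atoms: none
Why: Intramolecular Friedel–Crafts acylation: the anhydride converts acid 16 into mixed anhydride 17, which, as such or as the ion pair of its acylium ion, is attacked by the ring A carbon ortho to the ether oxygen; loss of a proton from the arenium ion restores ring A and leaves the aryl ketone bond C4–C4a. The closest known reaction type is the cyclisation of 3-aryloxypropanoic and enantioenriched 3-substituted 3-aryloxypropanoic acids to chroman-4-ones with trifluoroacetic anhydride or polyphosphoric acid. Ring C closes in a six-membered mode that is exo with respect to the acyl C=O and has the attacked aromatic bond C4a–C8a inside the new ring; no other ring size is open, because the para carbon of ring A is out of reach of the three-atom tether. No stereocentre is formed; C2, set in steps 6 and 7, is not a reacting centre and should be carried through unchanged. Regiochemistry needs no control because the two carbons ortho to the ether oxygen are related by the symmetry of the 3,5-bis(benzyloxy)phenoxy group, and each is ortho or para to all three oxygens. Chemoselectivity among the arenes follows from ring A being the only trioxygenated ring without a deactivating carbonyl and the only one within reach of the acyl group. Retention at C2 requires that the benzylic C2–O1 bond does not ionise, which is secured by the carbonate on the ring B oxygen, by the low temperature and by the absence of a mineral or Lewis acid.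

Step 11
Reactants: 18 benzyl 2-{2-(benzyloxy)-5-[5,7-bis(benzyloxy)-4-oxo-4H-chromen-2-yl]phenyl}-4-[(2S)-5,7-bis(benzyloxy)-4-oxochroman-2-yl]phenyl carbonate
Product: 19 (2S)-2-{3-[5-(5,7-dihydroxy-4-oxo-4H-chromen-2-yl)-2-hydroxyphenyl]-4-hydroxyphenyl}-5,7-dihydroxychroman-4-one
Conditions: H2 (1 atm), 10% Pd/C, THF/MeOH, rt
Reagents that add atoms: none
Why: Catalytic hydrogenolysis cleaves the five benzyl ethers to toluene and the benzyl carbonate to toluene and CO2 in one neutral operation, so the free flavanone meets neither acid nor base and C2 keeps its configuration. The reaction is stopped at complete debenzylation to avoid reduction of the flavone C2=C3 bond.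

## Compound list

1 | 2',4',6'-trihydroxyacetophenone | CC(=O)c1c(O)cc(O)cc1O | starting material
2 | 1-[2,4-bis(benzyloxy)-6-hydroxyphenyl]ethan-1-one | CC(=O)c1c(O)cc(OCc2ccccc2)cc1OCc1ccccc1 | intermediate
3 | 4-(benzyloxy)-3-bromobenzaldehyde | O=Cc1ccc(OCc2ccccc2)c(Br)c1 | starting material
4 | (E)-1-[2,4-bis(benzyloxy)-6-hydroxyphenyl]-3-[4-(benzyloxy)-3-bromophenyl]prop-2-en-1-one | O=C(/C=C/c1ccc(OCc2ccccc2)c(Br)c1)c1c(O)cc(OCc2ccccc2)cc1OCc1ccccc1 | intermediate
5 | racemic 5,7-bis(benzyloxy)-2-[4-(benzyloxy)-3-bromophenyl]chroman-4-one | O=C1CC(c2ccc(OCc3ccccc3)c(Br)c2)Oc2cc(OCc3ccccc3)cc(OCc3ccccc3)c21 | intermediate (not isolated)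
6 | 5,7-bis(benzyloxy)-2-[4-(benzyloxy)-3-bromophenyl]-4H-chromen-4-one | O=c1cc(-c2ccc(OCc3ccccc3)c(Br)c2)oc2cc(OCc3ccccc3)cc(OCc3ccccc3)c12 | intermediate
7 | 3-bromo-4-hydroxybenzaldehyde | O=Cc1ccc(O)c(Br)c1 | starting material
8 | 5,7-bis(benzyloxy)-2-[4-(benzyloxy)-3-(4,4,5,5-tetramethyl-1,3,2-dioxaborolan-2-yl)phenyl]-4H-chromen-4-one | O=c1cc(-c2ccc(OCc3ccccc3)c(B3OC(C)(C)C(C)(C)O3)c2)oc2cc(OCc3ccccc3)cc(OCc3ccccc3)c12 | intermediate (not isolated)
9 | 3-{2-(benzyloxy)-5-[5,7-bis(benzyloxy)-4-oxo-4H-chromen-2-yl]phenyl}-4-hydroxybenzaldehyde | O=Cc1ccc(O)c(-c2cc(-c3cc(=O)c4c(OCc5ccccc5)cc(OCc5ccccc5)cc4o3)ccc2OCc2ccccc2)c1 | intermediate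
10 | benzyl 2-{2-(benzyloxy)-5-[5,7-bis(benzyloxy)-4-oxo-4H-chromen-2-yl]phenyl}-4-formylphenyl carbonate | O=Cc1ccc(OC(=O)OCc2ccccc2)c(-c2cc(-c3cc(=O)c4c(OCc5ccccc5)cc(OCc5ccccc5)cc4o3)ccc2OCc2ccccc2)c1 | intermediate
11 | benzyl 2-{2-(benzyloxy)-5-[5,7-bis(benzyloxy)-4-oxo-4H-chromen-2-yl]phenyl}-4-[(1R)-1-hydroxybut-3-en-1-yl]phenyl carbonate | C=CC[C@@H](O)c1ccc(OC(=O)OCc2ccccc2)c(-c2cc(-c3cc(=O)c4c(OCc5ccccc5)cc(OCc5ccccc5)cc4o3)ccc2OCc2ccccc2)c1 | intermediate
12 | 3,5-bis(benzyloxy)phenol | Oc1cc(OCc2ccccc2)cc(OCc2ccccc2)c1 | starting material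
13 | benzyl 2-{2-(benzyloxy)-5-[5,7-bis(benzyloxy)-4-oxo-4H-chromen-2-yl]phenyl}-4-{(1S)-1-[3,5-bis(benzyloxy)phenoxy]but-3-en-1-yl}phenyl carbonate | C=CC[C@@H](c1ccc(OC(=O)OCc2ccccc2)c(-c2cc(-c3cc(=O)c4c(OCc5ccccc5)cc(OCc5ccccc5)cc4o3)ccc2OCc2ccccc2)c1)Oc1cc(OCc2ccccc2)cc(OCc2ccccc2)c1 | intermediate
14 | benzyl 2-{2-(benzyloxy)-5-[5,7-bis(benzyloxy)-4-oxo-4H-chromen-2-yl]phenyl}-4-{(1S)-1-[3,5-bis(benzyloxy)phenoxy]-3,4-dihydroxybutyl}phenyl carbonate, both epimers at the new carbinol carbon | OCC(O)C[C@@H](c1ccc(OC(=O)OCc2ccccc2)c(-c2cc(-c3cc(=O)c4c(OCc5ccccc5)cc(OCc5ccccc5)cc4o3)ccc2OCc2ccccc2)c1)Oc1cc(OCc2ccccc2)cc(OCc2ccccc2)c1 | intermediate (not isolated)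
15 | benzyl 2-{2-(benzyloxy)-5-[5,7-bis(benzyloxy)-4-oxo-4H-chromen-2-yl]phenyl}-4-{(1S)-1-[3,5-bis(benzyloxy)phenoxy]-3-oxopropyl}phenyl carbonate | O=CC[C@@H](c1ccc(OC(=O)OCc2ccccc2)c(-c2cc(-c3cc(=O)c4c(OCc5ccccc5)cc(OCc5ccccc5)cc4o3)ccc2OCc2ccccc2)c1)Oc1cc(OCc2ccccc2)cc(OCc2ccccc2)c1 | intermediate (used crude)
16 | (3S)-3-[3,5-bis(benzyloxy)phenoxy]-3-(3-{2-(benzyloxy)-5-[5,7-bis(benzyloxy)-4-oxo-4H-chromen-2-yl]phenyl}-4-{[(benzyloxy)carbonyl]oxy}phenyl)propanoic acid | OC(=O)C[C@@H](c1ccc(OC(=O)OCc2ccccc2)c(-c2cc(-c3cc(=O)c4c(OCc5ccccc5)cc(OCc5ccccc5)cc4o3)ccc2OCc2ccccc2)c1)Oc1cc(OCc2ccccc2)cc(OCc2ccccc2)c1 | intermediate (precursor of the key step)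
17 | mixed anhydride of acid 16 with trifluoroacetic acid, (3S) | O=C(C[C@@H](c1ccc(OC(=O)OCc2ccccc2)c(-c2cc(-c3cc(=O)c4c(OCc5ccccc5)cc(OCc5ccccc5)cc4o3)ccc2OCc2ccccc2)c1)Oc1cc(OCc2ccccc2)cc(OCc2ccccc2)c1)OC(=O)C(F)(F)F | intermediate (not isolated)
18 | benzyl 2-{2-(benzyloxy)-5-[5,7-bis(benzyloxy)-4-oxo-4H-chromen-2-yl]phenyl}-4-[(2S)-5,7-bis(benzyloxy)-4-oxochroman-2-yl]phenyl carbonate | O=C1C[C@@H](c2ccc(OC(=O)OCc3ccccc3)c(-c3cc(-c4cc(=O)c5c(OCc6ccccc6)cc(OCc6ccccc6)cc5o4)ccc3OCc3ccccc3)c2)Oc2cc(OCc3ccccc3)cc(OCc3ccccc3)c21 | intermediate (product of the key step)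
19 | (2S)-2-{3-[5-(5,7-dihydroxy-4-oxo-4H-chromen-2-yl)-2-hydroxyphenyl]-4-hydroxyphenyl}-5,7-dihydroxychroman-4-one | O=C1C[C@@H](c2ccc(O)c(-c3cc(-c4cc(=O)c5c(O)cc(O)cc5o4)ccc3O)c2)Oc2cc(O)cc(O)c21 | target

## Step count and risks

Total step count: 11. Longest linear sequence: 11 steps (1 to 19); 3, 7 and 12 enter as purchased compounds.

**Step 10 (key step).** The most likely failures are ionisation of the C2–O1 bond, with loss of optical purity or of the ring A phenol, and C-trifluoroacetylation of ring A by excess anhydride before ring closure; both stem from the strongly acidic, acylating medium. The fallback sets out from 16. The acid is converted under neutral conditions with 1-chloro-N,N,2-trimethylprop-1-en-1-amine in CH2Cl2 at 0 °C into (3S)-3-[3,5-bis(benzyloxy)phenoxy]-3-(3-{2-(benzyloxy)-5-[5,7-bis(benzyloxy)-4-oxo-4H-chromen-2-yl]phenyl}-4-{[(benzyloxy)carbonyl]oxy}phenyl)propanoyl chloride F1. This is cyclised with SnCl4 at −78 °C, a Lewis-acid Friedel–Crafts acylation free of protic acid and of any competing acyl donor. The fallback comes back to the route at 18.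

**Step 6.** Slow turnover and erosion of facial selectivity are possible, because the basic flavone carbonyl can compete for the phosphoric acid and the substrate may be poorly soluble in cold toluene, which lets the uncatalysed addition take over. The fallback sets out from 10 and replaces catalyst control by reagent control: Brown allylation with salt-free (+)-B-allyldiisopinocampheylborane (the series derived from (−)-α-pinene, which attacks the Re face of aromatic aldehydes) in Et2O at −78 °C, then oxidative work-up at pH 7. It comes back at 11 and makes no new compound (F0).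

**Step 8.** β-Elimination of the ring A aryloxide from the aldehyde (retro-oxa-Michael reaction, favoured by the amine base and by long contact with aqueous periodate) and over-oxidation by the osmium/periodate couple are the likely problems. The fallback sets out from 13 and separates the two events. Upjohn dihydroxylation (OsO4 cat., N-methylmorpholine N-oxide, acetone/H2O) gives diol 14, which is isolated. Criegee glycol cleavage with Pb(OAc)4 in dry CH2Cl2 at 0 °C then gives the aldehyde in a base-free, non-aqueous medium, filtered straight into step 9. The fallback comes back at 15 and makes no new compound (F0).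

**Step 11.** Over-reduction may occur: saturation of the flavone C2=C3 bond or hydrogenolytic opening of ring C at the benzylic C2–O1 bond, once the partly debenzylated material becomes poorly soluble and reaction times grow. The fallback sets out from 18 and uses Lewis-acid debenzylation: BCl3 with pentamethylbenzene as cation scavenger in CH2Cl2 at −78 °C. This should cleave the benzyl ethers and, by the same benzyl–oxygen heterolysis, the benzyl carbonate, whose carbonic acid loses CO2 on work-up. It comes back at 19 and makes no new compound (F0).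

**Step 4.** Protodeboronation or homocoupling of the electron-rich, ortho-alkoxy boronate 8, and slow oxidative addition into the phenoxide of 7, are the likely problems. The fallback sets out from 7 and reverses the polarity of the coupling. Miyaura borylation of 7 (B2pin2, Pd(dppf)Cl2, KOAc, 1,4-dioxane) gives 4-hydroxy-3-(4,4,5,5-tetramethyl-1,3,2-dioxaborolan-2-yl)benzaldehyde F2, which is isolated. F2 is then coupled with the more easily activated bromide 6 (Pd(OAc)2, SPhos, K3PO4, toluene/H2O). The fallback comes back at 9.

## Further compounds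

F1 | step 10 | (3S)-3-[3,5-bis(benzyloxy)phenoxy]-3-(3-{2-(benzyloxy)-5-[5,7-bis(benzyloxy)-4-oxo-4H-chromen-2-yl]phenyl}-4-{[(benzyloxy)carbonyl]oxy}phenyl)propanoyl chloride | O=C(Cl)C[C@@H](c1ccc(OC(=O)OCc2ccccc2)c(-c2cc(-c3cc(=O)c4c(OCc5ccccc5)cc(OCc5ccccc5)cc4o3)ccc2OCc2ccccc2)c1)Oc1cc(OCc2ccccc2)cc(OCc2ccccc2)c1
F0 | step 6 | none | none
F0 | step 8 | none | none
F0 | step 11 | none | none
F2 | step 4 | 4-hydroxy-3-(4,4,5,5-tetramethyl-1,3,2-dioxaborolan-2-yl)benzaldehyde | O=Cc1ccc(O)c(B2OC(C)(C)C(C)(C)O2)c1
A1 | alternative 1 | tert-butyl 2-diazo-3-oxo-3-[2-({3-[2-(methoxymethoxy)-5-(5,7-bis(methoxymethoxy)-4-oxo-4H-chromen-2-yl)phenyl]-4-(methoxymethoxy)phenyl}methoxy)-4,6-bis(tert-butyldimethylsilyloxy)phenyl]propanoate | [N-]=[N+]=C(C(=O)OC(C)(C)C)C(=O)c1c(OCc2ccc(OCOC)c(-c3cc(-c4cc(=O)c5c(OCOC)cc(OCOC)cc5o4)ccc3OCOC)c2)cc(O[Si](C)(C)C(C)(C)C)cc1O[Si](C)(C)C(C)(C)C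
A2 | alternative 1 | tert-butyl (2S)-flavanone-3-carboxylate of the biflavonoid, C3 undefined, methoxymethyl ethers on rings B, D and E, silyl ethers on ring A | O=C1C(C(=O)OC(C)(C)C)[C@@H](c2ccc(OCOC)c(-c3cc(-c4cc(=O)c5c(OCOC)cc(OCOC)cc5o4)ccc3OCOC)c2)Oc2cc(O[Si](C)(C)C(C)(C)C)cc(O[Si](C)(C)C(C)(C)C)c21
A3 | alternative 2 | 2-(hydroxymethyl)-3,5-bis(methoxymethoxy)phenol | OCc1c(O)cc(OCOC)cc1OCOC
A4 | alternative 2 | 6-methylidene-3,5-bis(methoxymethoxy)cyclohexa-2,4-dien-1-one (o-quinone methide) | C=C1C(=O)C=C(OCOC)C=C1OCOC
A5 | alternative 2 | 2-[3-(5-ethenyl-2-hydroxyphenyl)-4-(methoxymethoxy)phenyl]-5,7-bis(methoxymethoxy)-4H-chromen-4-one | C=Cc1ccc(O)c(-c2cc(-c3cc(=O)c4c(OCOC)cc(OCOC)cc4o3)ccc2OCOC)c1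
A6 | alternative 2 | (2S)-flavan–flavone with free ring B phenol, methoxymethyl ethers elsewhere | C1C[C@@H](c2ccc(O)c(-c3cc(-c4cc(=O)c5c(OCOC)cc(OCOC)cc5o4)ccc3OCOC)c2)Oc2cc(OCOC)cc(OCOC)c21
A7 | alternative 3 | (1S)-3-[2,4-bis(benzyloxy)-6-bromophenyl]-1-(4-(benzyloxy)-3-{2-(benzyloxy)-5-[5,7-bis(benzyloxy)-4-oxo-4H-chromen-2-yl]phenyl}phenyl)propan-1-ol | O[C@@H](CCc1c(Br)cc(OCc2ccccc2)cc1OCc1ccccc1)c1ccc(OCc2ccccc2)c(-c2cc(-c3cc(=O)c4c(OCc5ccccc5)cc(OCc5ccccc5)cc4o3)ccc2OCc2ccccc2)c1
A8 | alternative 3 | (2S)-flavan–flavone hexabenzyl ether | C1C[C@@H](c2ccc(OCc3ccccc3)c(-c3cc(-c4cc(=O)c5c(OCc6ccccc6)cc(OCc6ccccc6)cc5o4)ccc3OCc3ccccc3)c2)Oc2cc(OCc3ccccc3)cc(OCc3ccccc3)c21
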